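## Structural features

The target is the ester of (E)-4-hydroxycinnamic acid with the secondary hydroxyl of a sesquiterpene diol. Its core is a hydroazulene: a cyclopentane (C1–C5) and a cycloheptene (C1, C5–C10) share the C1–C5 bond in a trans fusion. Four stereocentres stand in a row: quaternary C1 (methyl), the ring-fusion methine C5, the tertiary carbinol C4 (hydroxyl and isopropyl) and the acylated carbinol C6. The C1 methyl and the C4 hydroxyl lie on one face (called β here), H5 and the C6 oxygen on the other (α), so the two oxygens are 1,3-anti across C5; the descriptors are 1R,4R,5S,6S. The trisubstituted C8=C9 alkene is β,γ to C6 and slips into conjugation whenever C6 is a ketone; the tertiary alcohol is β to the C6 oxygen, so ketone-stage intermediates can eliminate; the cinnamate with its free phenol tolerates neither hydrides nor organometallics. The real difficulty is the quaternary C1 next to a trans ring-fusion hydrogen that is flanked on both sides by oxygen-bearing stereocentres, in a medium ring with little conformational bias. The seven-membered ring carries oxygen at C6, the alkene at C8=C9 and the quaternary terminus C1, which is the pattern of a 1,4-cycloheptadiene (C5=C6 enol ether and C8=C9) built from a 2-siloxydiene (C7=C6–C5=C1) and a vinylcarbene (C8–C9=C10). The key step uses exactly this: it forms C7–C8 and C1–C10, closes the cycloheptene and sets C1, while the cyclopentane with its C4 carbonyl comes from 3-methylcyclopentenone.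

## Logic of the disconnections

**Ester C6–O.** 30 is traced to 29 and then to 24 and 27 by cutting the acyl–oxygen bond. The cinnamate would not survive any hydride or organometallic step, so it goes on last. This removes the whole aromatic part and leaves a diol. The forward acylation must choose the secondary over the tertiary hydroxyl, and the phenol must be masked (27 from 25 through 26).

**C4–isopropyl bond.** 24 and 23 go back to 22 by cutting the C4–CH(CH3)2 bond. The tertiary carbinol is the addition product of a ketone that is already latent in the starting enone. This removes one stereocentre and three carbons. The nucleophile must enter from the α face and must not enolise 22 toward C5, where a β-silyloxy group could leave.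

**C5–H and C6–H.** 22, 21, 20 and 19 go back to 18 without any skeletal cut: the C6–H bond comes from a ketone and the C5–H bond from the silyl enol ether. Two stereocentres are thereby reduced to one alkene. The forward steps must deliver a proton to C5 anti to the C1 methyl and a hydrogen to C6 from the methyl face, and must not let C8=C9 move while C6 is a ketone.

**C8 methyl.** 18 goes back through 17 and 16 to 15 by cutting C–O bonds only. The ester is needed as the acceptor of the carbenoid and is surplus afterwards. The order is chosen so that the ester is removed before C6 is unmasked: a ketone at C6 next to the unsaturated ester would invite migration of the alkene to C7=C8. The forward hydride displacement must occur at the primary carbon without allylic transposition and must spare the silyl enol ether and the ketal.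

**Key disconnection, C7–C8 and C1–C10.** 15 goes back through 14 to 8 and 13. Cutting these two bonds removes the seven-membered ring and the only stereocentre of 15, and leaves an achiral diene and a three-carbon diazo ester. The forward step must react at the terminal enol ether only, must give the cis-divinylcyclopropane with one absolute configuration, and must then pass a boat transition state with the C1 methyl pointing inward.

**Diene 8.** 8 goes back to 7 (O–Si bond) and 7 to 6, hence to 4 and 5 (bond between the ring carbon C5 and the acetyl carbon C6). This separates the ring from a two-carbon acyl unit. The forward enolisation must occur at the acetyl methyl, and the vinyl anion requires the ring ketone to be masked.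

**Bromide 4.** 4 goes back to 3 and, through 2, to 1 by cutting the ketal C–O bonds and the C–Br bond. The bromine is the handle for metalation and also keeps the alkene in place during ketalisation.

**Diazo ester 13.** 13 goes back through 12 and 11 to 10 and 9: the vinyl group comes from dehydration of a carbinol, the carbinol from a ketone, and the diazo group from diazo transfer to an active methylene. The forward elimination must give a compound that is used cold and at once.

## Other disconnections considered

**Alternative 1:** The cut is the C4–C5 bond of the cyclopentane. The lithiated dithiane at the end of the two-carbon chain on C1 of epoxide A1 would attack C5 of the α-epoxide from the rear in a 5-exo closure and give A2 with the trans fusion and the 6α-alkoxide.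
- In its favour: C5 and C6 are set together and stereospecifically by one SN2 event, the dithiane is a masked C4 ketone, and no β,γ-unsaturated ketone ever appears. On the control of C5 and C6 this alternative is the better of the two, since the chosen plan needs a separate protonation and a separate reduction.
- Against it: A1 needs an enantiopure cycloheptadiene with quaternary C1 already in place and an epoxidation on the face of the side chain, for which methyl versus CH2 on C1 offers little bias, and C8=C9 competes. The tether must reach the rear of C5 across the ring, against the preference for trans-diaxial opening. The strongly basic anion can instead isomerise the epoxide through the allylic C7 hydrogens.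
- Comparison: structurally A2 holds three of the four stereocentres, against one in 15. Mechanistically it is a polar closure governed by strain and basicity, where the chosen plan uses a carbenoid addition and a pericyclic ring expansion that needs no strong base. In step economy it is behind before the key step (ring and C1 built separately, dithiane removal added) and equal after it.

**Alternative 2:** The cut is the C1–C5 bond, which in the precursor is the C1–C6 bond of a cis-decalin. In monomesylate A3 the C6 alkoxide would push C1 from C6 to C5, anti to the equatorial mesylate, contracting ring A and enlarging ring B to give ketone A4.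
- In its favour: the shift is stereospecific (retention at C1, inversion at C5), so the trans fusion is fixed by the geometry of A3 and not by a protonation, which is better than the chosen plan at C5. A4 already carries C1, C4 and C5, and the C4 hydroxyl could later direct the reduction of C6. Decalins with an angular methyl are readily made in enantioenriched form.
- Against it: A3 is a densely functionalised decalin (tertiary silyl ether with isopropyl beside a cis-diol, plus the trisubstituted alkene) that needs a long linear preparation with stereochemical problems of its own. A4 is again a β,γ-unsaturated ketone with an epimerisable C5 and adds a β-silyloxy group that can leave.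
- Comparison: mechanistically an anionic 1,2-shift is more predictable than a congested boat Cope rearrangement, a point on which it is the equal or the better. In step economy it is longer before the key step and shorter after it; the chosen plan is the more convergent overall.

**Alternative 3:** The cut is the C1–C2 bond. Lewis acid activation of dienone A5 would trigger conrotatory 4π closure, loss of the silyl group placing the C2=C3 alkene, and protonation at C5, to give A6.
- In its favour: the cyclopentenone and the quaternary carbon arise in one step, silicon fixes the alkene position, and the C4 ketone needs no ketal steps, which is a point in its favour.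
- Against it: closure onto a fully substituted alkene terminus is among the slowest cases of this cyclisation. The sense of rotation is relayed only from C6. With the new bond formed anti to the silyloxy group, the C6 oxygen ends on the face of the C1 methyl, so A6 as formulated is the C6 epimer of what the target needs, and an inversion at C6 would have to be added. C5 is set by protonation, so here the alternative is only the equal of the chosen plan. C2=C3 must later be reduced in the presence of C8=C9, and the Lewis acid may ionise the allylic silyl ether.
- Comparison: A5 needs its own enantioselective synthesis, while the chosen plan creates C1 by catalyst control from achiral 8. Both rely on an orbital-symmetry-controlled step at a congested terminus, one cationic with strong Lewis acid, the other neutral with heat. Step counts would be similar.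

Key step: step 8

Assumption: Rh2(S-DOSP)4 is dirhodium tetrakis[(S)-1-(4-dodecylphenylsulfonyl)prolinate]; its antipode was chosen by analogy with the known sense of donor–acceptor carbenoid cyclopropanation (the S catalyst giving the 1R,2S diaryl cyclopropane from styrene), and if the sense were reversed for this diene, Rh2(R-DOSP)4 would be used instead.

## Route

Step 1
Reactants: 1 3-methylcyclopent-2-en-1-one
Product: 3 2-bromo-3-methylcyclopent-2-en-1-one, via dibromoketone 2 (not isolated)
Conditions: Br2, CH2Cl2, 0 °C; then Et3N, 0 °C to rt
Reagents that add atoms: bromine, BrBr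
Why: Bromine adds across the enone alkene and triethylamine removes HBr (the C2 proton is α to the carbonyl), the usual addition–elimination α-bromination of a cyclic enone; it gives the vinyl bromide needed for halogen–metal exchange.

Step 2
Reactants: 3 2-bromo-3-methylcyclopent-2-en-1-one
Product: 4 6-bromo-7-methyl-1,4-dioxaspiro[4.4]non-6-ene
Conditions: HOCH2CH2OH, p-TsOH (cat.), PhH, reflux, azeotropic removal of water
Reagents that add atoms: ethane-1,2-diol, OCCO
Why: Acid-catalysed ketalisation; the C2 bromine holds the alkene in the 2,3-position so that no deconjugated ketal is expected, and the dioxolane masks C4 through the organolithium, carbenoid and hydride steps.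

Step 3
Reactants: 4 6-bromo-7-methyl-1,4-dioxaspiro[4.4]non-6-ene; 5 N-methoxy-N-methylacetamide
Product: 7 1-(7-methyl-1,4-dioxaspiro[4.4]non-6-en-6-yl)ethan-1-one, via vinyllithium 6 (not isolated)
Conditions: n-BuLi, THF, −78 °C; then 5, −78 to 0 °C; H2O
Reagents that add atoms: none
Why: Bromine–lithium exchange gives vinyllithium 6 with the alkene position retained, and acylation by the N-methoxy-N-methylamide stops at the ketone because the chelated tetrahedral adduct collapses only on work-up.

Step 4
Reactants: 7 1-(7-methyl-1,4-dioxaspiro[4.4]non-6-en-6-yl)ethan-1-one
Product: 8 tert-butyl(dimethyl){[1-(7-methyl-1,4-dioxaspiro[4.4]non-6-en-6-yl)ethenyl]oxy}silane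
Conditions: TBSOTf, Et3N, CH2Cl2, 0 °C
Reagents that add atoms: tert-butyldimethylsilyl trifluoromethanesulfonate, CC(C)(C)[Si](C)(C)OS(=O)(=O)C(F)(F)F
Why: Soft enolisation: the silyl triflate activates the carbonyl oxygen and the amine removes a proton from the acetyl methyl, the only α-position, giving the 2-siloxydiene; γ-deprotonation would need a planar s-cis dienone that the flanking ketal and methyl disfavour, and the excess amine protects the ketal.

Step 5
Reactants: 9 methyl acetoacetate
Product: 10 methyl 2-diazo-3-oxobutanoate
Conditions: 4-AcNHC6H4SO2N3, Et3N, MeCN, 0 °C to rt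
Reagents that add atoms: 4-acetamidobenzenesulfonyl azide, CC(=O)Nc1ccc(cc1)S(=O)(=O)N=[N+]=[N-]
Why: Regitz diazo transfer to the doubly activated methylene of a β-keto ester.

Step 6
Reactants: 10 methyl 2-diazo-3-oxobutanoate
Product: 11 methyl 2-diazo-3-hydroxybutanoate
Conditions: NaBH4, MeOH, 0 °C
Reagents that add atoms: none
Why: Borohydride reduces the ketone chemoselectively while the ester and the diazo group are inert at 0 °C; the new carbinol centre is destroyed in step 7 and is left racemic.

Step 7
Reactants: 11 methyl 2-diazo-3-hydroxybutanoate
Product: 13 methyl 2-diazobut-3-enoate, via dichlorophosphate 12 (not isolated)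
Conditions: POCl3, Et3N, CH2Cl2, 0 °C; cold pentane extraction
Reagents that add atoms: none
Why: Phosphorylation of the secondary alcohol and amine-promoted β-elimination (dehydration) give the vinyl diazo ester; 13 closes slowly to a pyrazole at room temperature and is therefore kept cold and used at once.

Step 8
Reactants: 8 tert-butyl(dimethyl){[1-(7-methyl-1,4-dioxaspiro[4.4]non-6-en-6-yl)ethenyl]oxy}silane; 13 methyl 2-diazobut-3-enoate
Product: 15 (1R)-dienyl ester (C4 dioxolane; C5=C6 OTBS; C8=C9 bearing CO2Me on C8), via divinylcyclopropane 14 (not isolated)
Conditions: Rh2(S-DOSP)4 (1 mol %), hexane, −78 °C, slow addition of 13 (2 equiv), then to rt; PhMe, 80–100 °C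
Reagents that add atoms: none
Why: The catalyst turns 13 into a donor–acceptor vinylcarbenoid whose carbene carbon C8 adds to the terminal CH2 (C7) of the silyl enol ether of 8, the most electron-rich and least hindered alkene, to give cyclopropane 14 (bonds C7–C8 and C6–C8) with the cyclopentenyl group cis to the vinyl group, since such carbenoids place the alkene substituent on the donor side. Warming then drives the [3,3] shift of the cis-divinylcyclopropane through a boat transition state, which breaks C6–C8 and forms C1–C10. The closest known reaction type is the rhodium-carbenoid tandem cyclopropanation–Cope rearrangement of vinyldiazoacetates with dienes (formal [4+3] cycloaddition). The seven-membered ring is closed by this concerted suprafacial sigmatropic ring expansion and not by a polar cyclisation, so no other ring size can compete. The only stereocentre that survives, quaternary C1, is set by chirality transfer: the prolinate ligands fix the configuration of C6 and C8 in 14, and the boat geometry lets C10 reach only one face of the C5=C1 alkene. The step needs chemoselectivity for the enol ether over the tetrasubstituted ring alkene and the ketal oxygens; the nucleophilicity of the siloxy alkene secures it, and the hydrocarbon solvent suppresses ylide formation and attack at the vinylogous position of the carbenoid. The ring forces the C1 methyl to point into the boat, which is why heating is planned for the second stage.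

Step 9
Reactants: 15 (1R)-dienyl ester
Product: 16 (1R)-allylic alcohol (CH2OH on C8; C4 dioxolane; C5=C6 OTBS)
Conditions: i-Bu2AlH, CH2Cl2, −78 °C; aq. KNaC4H4O6
Reagents that add atoms: none
Why: 1,2-Reduction of the conjugated ester to the allylic alcohol; at −78 °C the silyl enol ether and the ketal are untouched and C1 is remote from any reacting site.

Step 10
Reactants: 16 (1R)-allylic alcohol
Product: 18 (1R)-silyl enol ether (CH3 on C8; C4 dioxolane; C5=C6 OTBS), via allylic mesylate 17 (not isolated)
Conditions: MsCl, Et3N, THF, −30 °C; then LiEt3BH, −30 °C to rt
Reagents that add atoms: none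
Why: Sulfonylation of the primary allylic alcohol and SN2 displacement by the borohydride (reductive deoxygenation of an allylic sulfonate) turn CH2OH into the C8 methyl; the primary centre and the small, strongly nucleophilic hydride favour direct over allylic attack, and any allylic chloride formed from 17 is reduced alike.

Step 11
Reactants: 18 (1R)-silyl enol ether
Product: 19 (1R,5S)-ketone (C6=O; C4 dioxolane; trans ring fusion)
Conditions: Bu4NF, AcOH, THF, −20 to 0 °C
Reagents that add atoms: none
Why: Fluoride cleaves the O–Si bond and acetic acid protonates the enolate on carbon (desilylative ketonisation of a silyl enol ether); on the flattened cycloheptadiene the C1 methyl stands nearly perpendicular to the enolate plane and screens the β face, so the proton should enter anti to it and give the trans fusion (H5 α), and the cold buffered medium keeps the β,γ-alkene in place.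

Step 12
Reactants: 19 (1R,5S)-ketone
Product: 20 (1R,5S,6S)-alcohol (6α-OH; C4 dioxolane)
Conditions: Li, NH3(l), THF, t-BuOH, −78 °C; NH4Cl
Reagents that add atoms: none
Why: Dissolving-metal reduction of a ketone gives the more stable equatorial alcohol, here 6α, on the face of H5 and away from the C1 methyl, whereas hydride reagents would be expected to attack from the open α face and give the axial 6β epimer; the isolated alkene and the ketal are inert.

Step 13
Reactants: 20 (1R,5S,6S)-alcohol
Product: 21 (1R,5S,6S)-silyl ether (6α-OTBS; C4 dioxolane)
Conditions: TBSOTf, 2,6-lutidine, CH2Cl2, −78 to 0 °C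
Reagents that add atoms: tert-butyldimethylsilyl trifluoromethanesulfonate, CC(C)(C)[Si](C)(C)OS(=O)(=O)C(F)(F)F
Why: Silylation of the hindered secondary hydroxyl with silyl triflate and a hindered pyridine base; the base and low temperature spare the dioxolane, and the non-chelating silyl ether is a poorer leaving group than an ester for the ketone stage that follows.

Step 14
Reactants: 21 (1R,5S,6S)-silyl ether
Product: 22 (1R,5S,6S)-ketone (C4=O; 6α-OTBS)
Conditions: PPTS, acetone/H2O, 50 °C
Reagents that add atoms: water, O
Why: Mild acid-catalysed hydrolysis of the dioxolane; the pyridinium salt is too weak an acid to cleave the secondary silyl ether, to enolise the new ketone toward C5 or to eliminate the β-silyloxy group.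

Step 15
Reactants: 22 (1R,5S,6S)-ketone
Product: 23 (1R,4R,5S,6S)-tertiary alcohol (4β-OH; 4α-isopropyl; 6α-OTBS)
Conditions: CeCl3, i-PrMgCl, THF, −78 °C
Reagents that add atoms: isopropylmagnesium chloride, CC(C)[Mg]Cl
Why: 1,2-Addition of the organocerium reagent formed in the flask, which is far less basic than the organomagnesium reagent and so suppresses enolisation toward C5 and loss of the silyloxy group; the nucleophile should enter the cyclopentanone from the α face, anti to the adjacent C5–C6 bond and the pseudo-axial C1 methyl, placing isopropyl α and hydroxyl β.

Step 16
Reactants: 23 (1R,4R,5S,6S)-tertiary alcohol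
Product: 24 (1R,4R,5S,6S)-diol
Conditions: Bu4NF, THF, rt to 45 °C
Reagents that add atoms: none
Why: Fluoride cleavage of the secondary silyl ether; the tertiary alcohol and the alkene are inert.

Step 17
Reactants: 25 (E)-4-hydroxycinnamic acid
Product: 27 (E)-4-(tert-butyldimethylsilyloxy)cinnamic acid, via bis-silyl compound 26 (not isolated)
Conditions: TBSCl, imidazole, DMF, rt; then AcOH/THF/H2O, rt
Reagents that add atoms: tert-butyldimethylsilyl chloride, CC(C)(C)[Si](C)(C)Cl
Why: Silylation of phenol and acid followed by selective hydrolysis of the much more labile silyl ester leaves the phenol masked, so that it cannot compete in the acylation of step 18.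

Step 18
Reactants: 24 (1R,4R,5S,6S)-diol; 27 (E)-4-(tert-butyldimethylsilyloxy)cinnamic acid
Product: 29 (1R,4R,5S,6S)-6-O-[(E)-4-(tert-butyldimethylsilyloxy)cinnamoyl] ester, via mixed anhydride 28 (not isolated)
Conditions: 2,4,6-Cl3C6H2COCl, Et3N, THF, rt; then 24, DMAP, PhMe, rt to 40 °C
Reagents that add atoms: none
Why: Yamaguchi esterification: mixed anhydride 28 passes the cinnamoyl group through the acylpyridinium ion to the secondary C6 hydroxyl, the tertiary C4 hydroxyl beside isopropyl being too hindered to react; the reaction occurs at oxygen, so C6 keeps its configuration.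

Step 19
Reactants: 29 (1R,4R,5S,6S)-silyl-protected ester
Product: 30 (1R,4R,5S,6S)-target, the 6-O-[(E)-4-hydroxycinnamoyl] ester of diol 24
Conditions: Bu4NF, AcOH, THF, 0 °C
Reagents that add atoms: none
Why: Buffered fluoride removes the aryl silyl ether, the most labile silyl group, at 0 °C; acetic acid keeps the phenoxide from attacking the ester or adding to the cinnamate.

## Compound list

1 | 3-methylcyclopent-2-en-1-one | CC1=CC(=O)CC1 | starting material
2 | 2,3-dibromo-3-methylcyclopentan-1-one (racemic) | CC1(Br)CCC(=O)C1Br | intermediate (not isolated)
3 | 2-bromo-3-methylcyclopent-2-en-1-one | CC1=C(Br)C(=O)CC1 | intermediate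
4 | 6-bromo-7-methyl-1,4-dioxaspiro[4.4]non-6-ene | CC1=C(Br)C2(CC1)OCCO2 | intermediate
5 | N-methoxy-N-methylacetamide | CC(=O)N(C)OC | starting material
6 | (7-methyl-1,4-dioxaspiro[4.4]non-6-en-6-yl)lithium | [Li]C1=C(C)CCC12OCCO2 | intermediate (not isolated)
7 | 1-(7-methyl-1,4-dioxaspiro[4.4]non-6-en-6-yl)ethan-1-one | CC(=O)C1=C(C)CCC12OCCO2 | intermediate
8 | tert-butyl(dimethyl){[1-(7-methyl-1,4-dioxaspiro[4.4]non-6-en-6-yl)ethenyl]oxy}silane | C=C(O[Si](C)(C)C(C)(C)C)C1=C(C)CCC12OCCO2 | intermediate
9 | methyl acetoacetate | CC(=O)CC(=O)OC | starting material
10 | methyl 2-diazo-3-oxobutanoate | CC(=O)C(=[N+]=[N-])C(=O)OC | intermediate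
11 | methyl 2-diazo-3-hydroxybutanoate (racemic) | CC(O)C(=[N+]=[N-])C(=O)OC | intermediate
12 | methyl 3-[(dichlorophosphoryl)oxy]-2-diazobutanoate (racemic) | CC(OP(=O)(Cl)Cl)C(=[N+]=[N-])C(=O)OC | intermediate (not isolated)
13 | methyl 2-diazobut-3-enoate | C=CC(=[N+]=[N-])C(=O)OC | intermediate
14 | methyl (1S,2R)-2-(tert-butyldimethylsilyloxy)-1-ethenyl-2-(7-methyl-1,4-dioxaspiro[4.4]non-6-en-6-yl)cyclopropane-1-carboxylate (vinyl and cyclopentenyl cis) | COC(=O)[C@]1(C=C)C[C@@]1(O[Si](C)(C)C(C)(C)C)C1=C(C)CCC12OCCO2 | intermediate (not isolated)
15 | (1R)-dienyl ester: hydroazulene with C1 methyl, C4 ethylene ketal, C5=C6 TBS enol ether, C8=C9 and CO2Me on C8 | COC(=O)C1=CC[C@@]2(C)CCC3(OCCO3)C2=C(O[Si](C)(C)C(C)(C)C)C1 | intermediate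
16 | (1R)-allylic alcohol: as 15 with CH2OH on C8 | OCC1=CC[C@@]2(C)CCC3(OCCO3)C2=C(O[Si](C)(C)C(C)(C)C)C1 | intermediate
17 | (1R)-allylic mesylate: as 16 with CH2OSO2CH3 on C8 | CS(=O)(=O)OCC1=CC[C@@]2(C)CCC3(OCCO3)C2=C(O[Si](C)(C)C(C)(C)C)C1 | intermediate (not isolated)
18 | (1R)-silyl enol ether: as 15 with CH3 on C8 | CC1=CC[C@@]2(C)CCC3(OCCO3)C2=C(O[Si](C)(C)C(C)(C)C)C1 | intermediate
19 | (1R,5S)-ketone: trans-fused, C6=O, C4 ethylene ketal, C8=C9 | CC1=CC[C@@]2(C)CCC3(OCCO3)[C@@H]2C(=O)C1 | intermediate
20 | (1R,5S,6S)-alcohol: 6α-OH (on the face of H5), C4 ethylene ketal | CC1=CC[C@@]2(C)CCC3(OCCO3)[C@@H]2[C@@H](O)C1 | intermediate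
21 | (1R,5S,6S)-silyl ether: 6α-OTBS, C4 ethylene ketal | CC1=CC[C@@]2(C)CCC3(OCCO3)[C@@H]2[C@@H](O[Si](C)(C)C(C)(C)C)C1 | intermediate
22 | (1R,5S,6S)-ketone: C4=O, 6α-OTBS, trans-fused | CC1=CC[C@@]2(C)CCC(=O)[C@@H]2[C@@H](O[Si](C)(C)C(C)(C)C)C1 | intermediate
23 | (1R,4R,5S,6S)-tertiary alcohol: 4β-OH, 4α-isopropyl, 6α-OTBS | CC1=CC[C@@]2(C)CC[C@@](O)(C(C)C)[C@@H]2[C@@H](O[Si](C)(C)C(C)(C)C)C1 | intermediate
24 | (3R,3aS,4S,8aR)-6,8a-dimethyl-3-(propan-2-yl)-1,2,3,3a,4,5,8,8a-octahydroazulene-3,4-diol (jaeschkeanadiol) | CC1=CC[C@@]2(C)CC[C@@](O)(C(C)C)[C@@H]2[C@@H](O)C1 | intermediate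
25 | (E)-4-hydroxycinnamic acid | OC(=O)/C=C/c1ccc(O)cc1 | starting material
26 | tert-butyldimethylsilyl (E)-4-(tert-butyldimethylsilyloxy)cinnamate | CC(C)(C)[Si](C)(C)Oc1ccc(/C=C/C(=O)O[Si](C)(C)C(C)(C)C)cc1 | intermediate (not isolated)
27 | (E)-4-(tert-butyldimethylsilyloxy)cinnamic acid | CC(C)(C)[Si](C)(C)Oc1ccc(/C=C/C(O)=O)cc1 | intermediate
28 | (E)-4-(tert-butyldimethylsilyloxy)cinnamic 2,4,6-trichlorobenzoic anhydride | CC(C)(C)[Si](C)(C)Oc1ccc(/C=C/C(=O)OC(=O)c2c(Cl)cc(Cl)cc2Cl)cc1 | intermediate (not isolated)
29 | (1R,4R,5S,6S)-6-O-[(E)-4-(tert-butyldimethylsilyloxy)cinnamoyl] ester of 24 | CC1=CC[C@@]2(C)CC[C@@](O)(C(C)C)[C@@H]2[C@@H](OC(=O)/C=C/c2ccc(O[Si](C)(C)C(C)(C)C)cc2)C1 | intermediate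
30 | (3R,3aS,4S,8aR)-3-hydroxy-6,8a-dimethyl-3-(propan-2-yl)-1,2,3,3a,4,5,8,8a-octahydroazulen-4-yl (2E)-3-(4-hydroxyphenyl)prop-2-enoate | CC1=CC[C@@]2(C)CC[C@@](O)(C(C)C)[C@@H]2[C@@H](OC(=O)/C=C/c2ccc(O)cc2)C1 | target

## Step count and least certain steps

Total: 19 steps. Longest linear sequence: 15 steps (steps 1–4, 8–16, 18, 19); steps 5–7 and step 17 are side branches.

**Step 8 (key step).** The most likely failure is loss of stereochemical information. The boat with the inward C1 methyl needs heat, and at that temperature the donor–acceptor cyclopropane can open at C6–C8 and reclose, or the isomer with the siloxy group cis to the vinyl group must first isomerise. Either process erodes the enantiomeric purity that the catalyst installed. A second risk is carbenoid capture by a ketal oxygen. Fallback, setting out from 20 and coming back at 20: material of insufficient enantiomeric purity (in the limit, material from a run with achiral Rh2(O2CC7H15)4 in hot toluene, where only the Cope stage has to be driven) is carried to 20 and esterified with (S)-2-methoxy-2-phenylacetic acid (DCC, DMAP). This gives the wanted (S)-2-methoxy-2-phenylacetate of 20, F1, and the diastereomeric ester of the antipodal alcohol, F2. They are separated by chromatography or crystallisation, and F1 is saponified (LiOH, THF/MeOH/H2O) to 20. Stereocontrol then rests on resolution and not on the catalyst.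

**Step 11.** The likely failure is protonation on the wrong face of the enolate. The two faces of C5 differ only by the methyl and the ring CH2 on C1, so a cis ring fusion is possible. Base-induced migration of C8=C9 into conjugation is the second risk, and it rules out simple equilibration of C5 at this stage. Fallback, setting out from 15 and coming back at 20: the silyl enol ether of 15 is converted into the enol triflate F3 (CsF, PhNTf2, DME), which is reduced to the C5=C6 alkene F4 (Pd(OAc)2, PPh3, Bu3N, HCO2H, DMF). Hydroboration–oxidation (BH3·SMe2, THF, 0 °C; NaBO3) from the face opposite the C1 methyl adds H to C5 and OH to C6 in a syn manner and should give the hydroxy ester F5 with H5 and the C6 hydroxyl both α; the electron-poor unsaturated ester should react more slowly than the isolated alkene. Reduction with i-Bu2AlH gives the diol F6; selective mesylation of the primary allylic hydroxyl (MsCl, Et3N, −40 °C) gives the mesylate F7, which LiEt3BH converts to 20. C5 and C6 are then set by one stereospecific addition and not by protonation and reduction.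

**Step 12.** The likely failure is incomplete selectivity for the equatorial alcohol, or enolisation under the basic conditions with opening of the β-ketal or movement of the alkene. Fallback, setting out from 19 and coming back at 20: reduction with Li(s-Bu)3BH (THF, −78 °C) from the open α face should give the axial 6β-alcohol F8. Mitsunobu esterification with 4-nitrobenzoic acid (PPh3, DIAD) inverts C6 to the 6α-4-nitrobenzoate F9, and K2CO3 in MeOH releases 20. The configuration then comes from kinetic hydride attack followed by SN2 inversion.

**Step 15.** The likely failures are enolisation of 22 toward C5 with loss of the β-silyloxy group, reduction of the hindered ketone by β-hydride transfer from the isopropyl reagent, or competing attack from the β face because the 6α-silyloxy group crowds the α face. Fallback, setting out from 22 and coming back at 23: CH2=C(CH3)MgBr with CeCl3 (THF, −78 °C), a smaller sp2 nucleophile that cannot act as a hydride donor, gives the isopropenyl carbinol F10. Hydrogenation of its 1,1-disubstituted alkene with RhCl(PPh3)3 and H2 in benzene, which should spare the trisubstituted ring alkene, gives 23.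

## Further compounds

F1 | step 8 | (S)-2-methoxy-2-phenylacetate of 20 (wanted diastereomer) | CC1=CC[C@@]2(C)CCC3(OCCO3)[C@@H]2[C@@H](OC(=O)[C@@H](OC)c2ccccc2)C1
F2 | step 8 | (S)-2-methoxy-2-phenylacetate of the antipode of 20 (diastereomer to be removed) | CC1=CC[C@]2(C)CCC3(OCCO3)[C@H]2[C@H](OC(=O)[C@@H](OC)c2ccccc2)C1
F3 | step 11 | (1R)-enol triflate: as 15 with OSO2CF3 on C6 | COC(=O)C1=CC[C@@]2(C)CCC3(OCCO3)C2=C(OS(=O)(=O)C(F)(F)F)C1
F4 | step 11 | (1R)-diene ester: as 15 with H on C6 | COC(=O)C1=CC[C@@]2(C)CCC3(OCCO3)C2=CC1
F5 | step 11 | (1R,5S,6S)-hydroxy ester: trans-fused, 6α-OH, CO2Me on C8 | COC(=O)C1=CC[C@@]2(C)CCC3(OCCO3)[C@@H]2[C@@H](O)C1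
F6 | step 11 | (1R,5S,6S)-diol: 6α-OH and CH2OH on C8 | OCC1=CC[C@@]2(C)CCC3(OCCO3)[C@@H]2[C@@H](O)C1
F7 | step 11 | (1R,5S,6S)-primary allylic mesylate of F6 | CS(=O)(=O)OCC1=CC[C@@]2(C)CCC3(OCCO3)[C@@H]2[C@@H](O)C1
F8 | step 12 | (1R,5S,6R)-alcohol: 6β-OH epimer of 20 | CC1=CC[C@@]2(C)CCC3(OCCO3)[C@@H]2[C@H](O)C1
F9 | step 12 | 6α-(4-nitrobenzoate) of 20 | CC1=CC[C@@]2(C)CCC3(OCCO3)[C@@H]2[C@@H](OC(=O)c2ccc(cc2)[N+](=O)[O-])C1
F10 | step 15 | isopropenyl carbinol: as 23 with prop-1-en-2-yl at C4 | CC1=CC[C@@]2(C)CC[C@@](O)(C(C)=C)[C@@H]2[C@@H](O[Si](C)(C)C(C)(C)C)C1
A1 | alternative 1 | α-epoxide with 2-(1,3-dithian-2-yl)ethyl chain on quaternary C1 | CC1=CC[C@@](C)(CCC2SCCCS2)[C@H]2O[C@H]2C1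
A2 | alternative 1 | trans-fused hydroazulene with C4 dithiane and 6α-hydroxyl | CC1=CC[C@@]2(C)CCC3(SCCCS3)[C@@H]2[C@@H](O)C1
A3 | alternative 2 | cis-decalin: C6 tertiary hydroxyl, C5 equatorial mesylate, C4 trimethylsilyl ether with isopropyl | CC1=CC[C@@]2(C)CC[C@@](O[Si](C)(C)C)(C(C)C)[C@H](OS(C)(=O)=O)[C@@]2(O)C1
A4 | alternative 2 | trans-fused hydroazulen-6-one with C4 trimethylsilyl ether and isopropyl | CC1=CC[C@@]2(C)CC[C@@](O[Si](C)(C)C)(C(C)C)[C@@H]2C(=O)C1
A5 | alternative 3 | cross-conjugated dienone: 2-[(E)-3-(trimethylsilyl)acryloyl]cyclohepta-1,4-diene with C6 silyl ether | CC1=CCC(C)=C(C(=O)/C=C/[Si](C)(C)C)[C@H](O[Si](C)(C)C(C)(C)C)C1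
A6 | alternative 3 | trans-fused cyclopentenone with quaternary C1 and C6 silyl ether on the face of the C1 methyl | CC1=CC[C@@]2(C)C=CC(=O)[C@@H]2[C@H](O[Si](C)(C)C(C)(C)C)C1
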